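Late in Tuesday's run the ratio ρ = c(left-handed substrate)/c(right-handed substrate) reads 0.484 at 1.50 h and 0.450 at 3.00 h, while the readings of both substrates keep falling. The new flask repeats that charge with more added ligand.

the same everywhere: left-handed substrate 20 mM; right-handed substrate 20 mM; free catalyst 5 mol%; racemization catalyst 0.66 mol%

| flask | reagent | added ligand | remark | time |
|---|---|---|---|---|
| Tuesday's | 4 equiv | 0.14 mM | run made earlier |  |
| flask | 4.00 equiv | 0.28 mM |  | 10 h |

Tuesday's run (percent of the left-handed substrate and right-handed substrate together charged)

| time / h | left-handed substrate / % | right-handed substrate / % |
|---|---|---|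
| 0.200 | 31 | 47 |
| 0.667 | 21 | 41 |
| 1.00 | 19 | 37 |
| 1.50 | 15 | 31 |
| 2.50 | 13 | 27 |
| 3.00 | 9 | 20 |

(each reading ± 2 percentage points)

- free catalyst is single-handed; left-handed substrate and right-handed substrate are mirror images of each other, charged as a racemate, each of them at the stated concentration
- what was read earlier has a scatter of 2 percentage points, one standard deviation
- steps thought possible: reagent + free catalyst + left-handed substrate -> free catalyst + left-handed product; reagent + free catalyst + right-handed substrate -> free catalyst + right-handed product; left-handed substrate + racemization catalyst <-> right-handed substrate + racemization catalyst; 2 free catalyst <-> resting dimer; racemization catalyst + added ligand <-> idle complex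
- an excess is the difference of the two amounts in percent of their sum
- an excess is below zero if the other one leads
- no earlier run changes the charge of added ligand; that part of a forecast is a guess

- part of the left-handed substrate and right-handed substrate charged together that has reacted at 10 h
- excess of left-handed product over right-handed product in the product at 10 h
- excess of right-handed substrate over left-handed substrate among what is left of the two at 10 h

Freeze what changes slowly, c(reagent) and c(free catalyst). Each substrate then reacts pseudo-first-order: left-handed with constant a, its rate constant times c(reagent) and c(free catalyst), and right-handed likewise with b. Racemization turns each substrate into the other with constant r. Setting the change of ln ρ to zero gives a − b = r(1/ρ − ρ). So the lead D = (a − b)/r, the net pull of the product steps over racemization, equals 1/ρ − ρ. The last three Tuesday readings give ρ = 0.474, hence D = 1.63.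

In the new flask the catalyst charge is Tuesday's, so a − b changes with c(reagent). From the readings, Tuesday's reagent stood near 0.700 of its charge at 2.50 h; for the new flask late in its run I take 0.5, the reagent's level with the pair used up. The ligand charge is twice Tuesday's, and no earlier run changes it, so I guess that r falls in that proportion. My D is then 2.33, and ρ = (√(D² + 4) − D)/2 gives 0.370. With eS = (1 − ρ)/(1 + ρ), that makes eS 46.0 %, a figure resting on that guess.

The forecast, whose eS differs from mine, gave c 87 %, eP 35 % and eS 85 %, reasoning that “If binding is tight, free racemization catalyst falls sharply”.

The flask gives c 86.6 %, eP 85.1 % and eS 46.0 % at 10 h.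

    reagent + free catalyst + left-handed substrate → free catalyst + left-handed product (k = 936 L² mol⁻² min⁻¹)
    reagent + free catalyst + right-handed substrate → free catalyst + right-handed product (k = 32.5 L² mol⁻² min⁻¹)
    left-handed substrate + racemization catalyst ⇌ right-handed substrate + racemization catalyst, rate k3*[racemization catalyst]*[left-handed substrate] forward; the back reaction follows from the equilibrium constant (k = 175 L mol⁻¹ min⁻¹)
    2 free catalyst ⇌ resting dimer (K = 9750 L mol⁻¹, k = 61.0 L mol⁻¹ min⁻¹)
    racemization catalyst + added ligand ⇌ idle complex, settled at all times (K = 31400 L mol⁻¹)

At 1.15 h the flask's left-handed product step uses left-handed substrate 3.4 times as fast as forward racemization. At 10 h the flask's ρ of 0.370 gives D = 2.34, against 1.63 read from Tuesday's run. The neighbour flask with 12 mol% of free catalyst keeps, at 10 h, 13.6 % of that charge free and 54.3 % of its reagent, which scales D to 3.61. That means ρ = 0.259 and eS 58.9 %; the computed excess there is 58.6 %.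

Readings and results are simulated for an exercise, and the scatter is random.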